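Remark on the chemistry: atoms are numbered as in kaurane, so that 28 is a 6,7-secokauran-7,20-olide: C17H2=C16, C15(=O), quaternary C8, C7(=O)–O–C20H2–C10 (lactone), C1(OAc), C2, C3, C4(CH3)2, C5(C6H2OH), C9, C11(OH), C12, C13, C14(OH). C15 in 24–26 is carried as a mixture of epimers because it ends as the ketone.

## Structural features

The target has four rings: cyclohexane ring A (C1–C5, C10); a δ-lactone (C7, C8, C9, C10, C20, O) that is spiro-joined to ring A at C10 and cis-fused to ring C across C8–C9; and rings C (C8, C9, C11–C14) and D (C8, C14, C13, C16, C15), which form a bicyclo[3.2.1]octane with a quaternary bridgehead C8. C8 carries three oxygenated carbons: the lactone carbonyl C7, the ketone C15 and the carbinol C14. It is therefore the α-carbon of a β-keto lactone, and O14 is a β-hydroxy carbonyl oxygen twice over. There are eight stereocentres (C1, C5, C10, C9, C8, C11, C13, C14); six are contiguous (C1–C10–C9–C8–C14–C13), and C10–C9–C8 is a quaternary–tertiary–quaternary array. On ring C the oxygens at C11 and C14 are cis-1,4 to each other and lie on the face of the C15–C16 bridge, opposite to C7 and C10. Fragile groups are the exo-methylene enone (C17=C16–C15=O), the 14-hydroxy-15-ketone (retro-aldol cleavage of C8–C14 under base), the lactone, and the single acetate at C1 beside three free hydroxyl groups. The real difficulty is ring C, with four stereocentres including C8, attached to the hindered spiro centre C10. The key step exploits two features: the C8=C9 bond of a lactone that is acylated at C8 is a doubly activated cis-dienophile, and C11–C12–C13–C14 with its two cis oxygens is a 1,4-dioxygenated (E,E)-diene. One Diels–Alder reaction therefore forms C9–C11 and C8–C14, closes ring C and sets C8, C9, C11 and C14 together.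

## Logic of the disconnections

28 ⇒ 27. The O–Si bonds at O6, O11 and O14 are cut last. The free 14-hydroxy ketone is base-labile and four hydroxyl groups could not be told apart for acetylation, so three stay silylated while the C1 acetate is already in place. The forward step must remove silicon without base.

27 ⇒ 26 ⇒ 24. C15=O is taken back to the carbinol, then the C13–C16 bond of ring D is cut and the C16=C17 methylene is traced to a terminal alkyne. Ring D and the methylene group thus come from one enyne cyclization, and the bicyclo[3.2.1]octane becomes the cyclohexene 24. The forward step needs 5-exo closure at C13 rather than 6-endo closure at C12; delivery from the C15 face fixes C13.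

24 ⇒ 22 + 23. The C15–C16 bond is cut at the only aldehyde, so the two-carbon unit comes from a commercial reagent. The addition must spare the lactone and the acetate.

22 ⇒ 18 + 21 (key). C9–C11 and C8–C14 are cut together, because a cis-1,4-dioxygenated cyclohexene flanking a bond whose C8 end is a 1,3-dicarbonyl carbon is a Diels–Alder retron. Ring C and four stereocentres disappear at once; what remains is a spirolactone with three stereocentres and an achiral four-carbon diene. The forward step demands a formyl-endo transition state, approach to the face of C8=C9 that lies on the C1 side, reaction at C=C and not at the C=C–C=O heterodiene, and tolerance of quaternary C10 next to C9.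

21 ⇒ 19. The two O–Si bonds are exchanged for O-acetyl. Silyl ethers can be removed at the end beside the C1 acetate; acetates could not. The (E,E) geometry must be kept.

18 ⇒ 16 ⇒ 13 + 14. The C8=C9 π bond is cut back to C8–H/C9–H, then the C8–C15 bond, since C8 is the lactone α-carbon. This leaves a plain spirolactone. Formylation must work without strong base because the C1 acetate is present, and the elimination must go toward C9.

13 ⇒ 10 + 11. C9–C10 and O20–C7 are cut. The quaternary spiro carbon is best made from a tertiary radical, and the oxirane oxygen becomes the lactone oxygen. The lactone ring and C10 then come from an oxirane and an acrylate. The forward step needs addition anti to the C1 and C5 substituents, conjugate addition faster than reduction of the radical, and lactonization faster than acyl transfer from O1.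

10 ⇒ 9 ⇒ 8 ⇒ 7 ⇒ 6 ⇒ 5. The O1–acetyl bond and the C10/C20 oxirane are cut, then the C1–O bond itself, which is traced to an oxirane on C1=C10 of 5 opened toward the C20 methyl. The C6 hydroxyl can direct oxygen to C1 on its own face, so C1 is set from C5 and all ring-A oxygens come from one alkene. Both epoxidations must be syn-directed, and the proton must be taken from C20, not C2.

5 ⇒ 4 ⇒ 2 + 3 ⇒ 1. The C5–C6 bond is cut as a [2,3]-shift, then the O–CH2 bond, then the C1–H bond (hydride). The one ring-A stereocentre that cannot be derived from another is set by catalytic asymmetric reduction and then transposed, which leads back to an achiral commercial enone. The forward steps need high enantioselectivity and a suprafacial shift without [1,2] competition.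

## Other disconnections considered

Alternative 1: This is the cut that comes to mind first. C9–C11 and C8–C15 are cut in separate steps. Ring C would be closed by SmI2-mediated ketyl–olefin cyclization of aldehyde A1 (C11 aldehyde onto C9 of the unsaturated spirolactone), and ring D afterwards by oxidative cyclization of the lactone silyl ketene acetal onto the isopropenyl group at C13. The chosen plan is preferred for three reasons. The C14 oxygen is β to the lactone carbonyl, so any enolate or ketene acetal at C8 needed for the C8–C15 closure is expected to expel it. C11 and C14 would be set in unrelated events, with C14 and C13 carried through an acyclic chain. Two ring closures and a chiral side-chain synthesis would replace one cycloaddition with a four-carbon diene.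

Alternative 2: C9–C10 and O20–C7 are cut between two carbocycles. The C10 radical from 10 would add to the cyclohexenone ester A2 and lactonize to the β-keto lactone A3; ring D would follow by C8 allylation and palladium-catalysed intramolecular α-vinylation of the C14 ketone. The chosen plan is preferred because here C14 arrives as a ketone. Its reduction would need hydride from the face covered by the axial C9–C10 bond, so attack from the open face over C15–C16 and the wrong C14 epimer are expected. The acceptor is also β-substituted and cyclic, a second enantiopure fragment is needed, and C15 would need a late allylic oxidation.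

Alternative 3: This is the biomimetic route, in which C6–C7 is reconnected. Oxidative glycol cleavage (NaIO4 or Pb(OAc)4) of the 6,7-diol hemiketal A4 of the 7,20-epoxykaurane series would give the seco aldehyde A5, and selective reduction of the C6 aldehyde would follow. The chosen plan is preferred because A4 has one more ring and two more stereocentres (C6, C7) than the target and still contains the whole C10–C9–C8 array and the bicyclooctane. The cleavage therefore removes none of the real difficulty, lengthens the synthesis, and ends with an aldehyde reduction beside an enone.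

Key step: step 13

## Steps

Step 1
Reactants: 1 2,4,4-trimethylcyclohex-2-en-1-one
Product: 2 (S)-2,4,4-trimethylcyclohex-2-en-1-ol
Conditions: (R)-2-methyl-CBS-oxazaborolidine (10 mol %), BH3·SMe2, THF, −20 °C; then MeOH, H2O
Reagents that add atoms: none
Why: Corey–Bakshi–Shibata reduction: the oxazaborolidine–borane complex binds the carbonyl anti to the larger trisubstituted alkenyl side and delivers hydride to one face, which with the (R)-catalyst should set C1 as S; 1,2-reduction is favoured over conjugate reduction at low temperature.

Step 2
Reactants: 2 (S)-2,4,4-trimethylcyclohex-2-en-1-ol; 3 tributyl(iodomethyl)stannane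
Product: 4 tributyl{[(S)-2,4,4-trimethylcyclohex-2-en-1-yl]oxymethyl}stannane
Conditions: KH, 18-crown-6 (cat.), THF, 0 °C to 25 °C
Reagents that add atoms: none
Why: Williamson ether synthesis: the potassium alkoxide displaces iodide from the primary iodomethylstannane (SN2); the C1 stereocentre is not touched.

Step 3
Reactants: 4 tributyl{[(S)-2,4,4-trimethylcyclohex-2-en-1-yl]oxymethyl}stannane
Product: 5 (R)-α-cyclogeraniol [(R)-(2,6,6-trimethylcyclohex-2-en-1-yl)methanol]
Conditions: n-BuLi, THF, −78 °C; then H2O
Reagents that add atoms: none
Why: Tin–lithium exchange gives an α-alkoxymethyllithium that undergoes the [2,3]-Wittig (Still–Wittig) rearrangement through a five-membered envelope transition state. The shift is suprafacial, so the new C5–C6 bond forms on the ring face that carried the C1 oxygen; this should transfer S at C1 into R at C5 and move the double bond to C1=C10.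

Step 4
Reactants: 5 (R)-α-cyclogeraniol
Product: 6 cis-epoxy alcohol (1,3,3-trimethyl-7-oxabicyclo[4.1.0]heptan-2-yl)methanol with the oxirane oxygen cis to CH2OH
Conditions: VO(acac)2 (2 mol %), t-BuOOH, CH2Cl2, 0 °C to 25 °C
Reagents that add atoms: tert-butyl hydroperoxide CC(C)(C)OO
Why: Hydroxyl-directed epoxidation: the homoallylic alcohol binds the vanadium tert-butylperoxo complex and oxygen is delivered to the C1=C10 face syn to the CH2OH arm, which should set the C1–O bond cis to C6.

Step 5
Reactants: 6 cis-epoxy alcohol
Product: 7 cis-epoxy silyl ether tert-butyldiphenyl[(1,3,3-trimethyl-7-oxabicyclo[4.1.0]heptan-2-yl)methoxy]silane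
Conditions: TBDPSCl, imidazole, DMF, 25 °C
Reagents that add atoms: tert-butyldiphenylsilyl chloride CC(C)(C)[Si](Cl)(c1ccccc1)c1ccccc1
Why: Standard silylation of the primary alcohol; the bulky ether is kept to the last step and later adds to the shielding of the C5 side of the dienophile.

Step 6
Reactants: 7 cis-epoxy silyl ether
Product: 8 (1S,3R)-3-[(tert-butyldiphenylsilyloxy)methyl]-4,4-dimethyl-2-methylidenecyclohexan-1-ol (OH cis to the CH2OSi arm)
Conditions: Et2AlCl, lithium 2,2,6,6-tetramethylpiperidide, toluene, 0 °C; then aq. potassium sodium tartrate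
Reagents that add atoms: none
Why: Epoxide-to-allylic-alcohol isomerization with an aluminium amide: aluminium activates the oxirane and the amide removes a syn β-hydrogen from the least hindered position (the C20 methyl; H5 is anti to the oxirane) in a cyclic transition state. The more substituted C10–O bond breaks and the C1–O bond keeps its configuration.

Step 7
Reactants: 8 allylic alcohol
Product: 9 spiro-epoxy alcohol 8-[(tert-butyldiphenylsilyloxy)methyl]-7,7-dimethyl-1-oxaspiro[2.5]octan-4-ol (OH, CH2OSi arm and oxirane oxygen mutually cis)
Conditions: VO(acac)2 (5 mol %), t-BuOOH, CH2Cl2, 0 °C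
Reagents that add atoms: tert-butyl hydroperoxide CC(C)(C)OO
Why: Hydroxyl-directed epoxidation of the allylic alcohol delivers oxygen syn to the C1 hydroxyl; the configuration at C10 is erased in step 9, and a single diastereomer only eases handling.

Step 8
Reactants: 9 spiro-epoxy alcohol
Product: 10 spiro-epoxy acetate 8-[(tert-butyldiphenylsilyloxy)methyl]-7,7-dimethyl-1-oxaspiro[2.5]octan-4-yl acetate
Conditions: Ac2O, pyridine, DMAP (cat.), CH2Cl2, 0 °C to 25 °C
Reagents that add atoms: acetic anhydride CC(=O)OC(C)=O
Why: Nucleophile-catalysed acylation of the secondary alcohol installs the C1 acetate of the target early, which avoids any late differentiation of four hydroxyl groups; no alkoxide is formed, so the oxirane should not migrate.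

Step 9
Reactants: 10 spiro-epoxy acetate; 11 2,2,2-trifluoroethyl acrylate
Product: 13 spirolactone 7-[(tert-butyldiphenylsilyloxy)methyl]-8,8-dimethyl-3-oxo-2-oxaspiro[5.5]undecan-11-yl acetate (OAc, CH2OSi arm and lactone CH2O on one face of ring A), via hydroxy ester 12 (not isolated)
Conditions: Cp2TiCl2 (2.5 equiv), Zn dust, 11 (5 equiv), THF, 25 °C, slow addition of 10; then aq. HCl
Reagents that add atoms: none
Why: Reductive epoxide opening by Cp2TiCl (trivalent titanium, single-electron transfer) cleaves the C10–O bond to the tertiary C10 radical, which should add to the acrylate (Giese addition) faster than it is reduced. The new C9–C10 bond forms on the face opposite to the C1 acetoxy group, the C5 arm and the axial C4 methyl, which sets C10. The α-ester radical is then reduced and protonated, and the C20 titanium alkoxide closes the δ-lactone on the activated trifluoroethyl ester.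

Step 10
Reactants: 13 spirolactone; 14 tert-butoxybis(dimethylamino)methane
Product: 16 α-formyl spirolactone (4-formyl derivative of 13; enol tautomer in equilibrium), via enaminone 15 (not isolated)
Conditions: 14 (3 equiv), toluene, 90 °C; then 1 M HCl, THF, 0 °C
Reagents that add atoms: water O
Why: Aminomethylenation of the lactone α-methylene C8, the most acidic C–H in 13, gives the vinylogous carbamate without strong base, so the acetate should survive. Brief aqueous acid hydrolyses it to the α-formyl lactone, a formal Claisen formylation that creates the C8–C15 bond.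

Step 11
Reactants: 16 α-formyl spirolactone
Product: 18 dienophile 7-[(tert-butyldiphenylsilyloxy)methyl]-4-formyl-8,8-dimethyl-3-oxo-2-oxaspiro[5.5]undec-4-en-11-yl acetate, via selenide 17 (not isolated)
Conditions: PhSeCl, pyridine, CH2Cl2, 0 °C; then 30% H2O2, 0 °C
Reagents that add atoms: none
Why: The enol of 16 is selenenylated at C8, and the derived selenoxide undergoes syn-elimination toward the only usable β-hydrogens at C9 (α-selenenylation–selenoxide elimination) to give the C8=C9 bond. 18 is a reactive, doubly activated alkene and is used at once.

Step 12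
Reactants: 19 (1E,3E)-buta-1,3-diene-1,4-diyl diacetate
Product: 21 (1E,3E)-1,4-bis(tert-butyldimethylsilyloxy)buta-1,3-diene, via dienediolate 20 (not isolated)
Conditions: MeLi (4.1 equiv), THF, −78 °C to 0 °C; then TBSCl, DMPU, −78 °C to 25 °C
Reagents that add atoms: tert-butyldimethylsilyl chloride CC(C)(C)[Si](C)(C)Cl
Why: Methyllithium cleaves each enol acetate to a lithium enolate with retention of double-bond geometry (enol ester cleavage), and O-silylation of the dienediolate should keep the (E,E) geometry that later gives the cis-1,4 relation of O11 and O14.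

Step 13
Reactants: 18 dienophile; 21 (1E,3E)-1,4-bis(tert-butyldimethylsilyloxy)buta-1,3-diene
Product: 22 cycloadduct aldehyde (spiro[cyclohexane-1,4'-isochroman]-1'-one core: 8a'-formyl, 5',8'-bis(tert-butyldimethylsilyloxy), C12=C13 alkene; CHO, O11 and O14 all on one face of ring C, lactone cis-fused on the other; ring A as in 18)
Conditions: 21 (3 equiv), toluene, BHT (cat.), 25 °C to 70 °C
Reagents that add atoms: none
Why: The step is a concerted but asynchronous normal-demand [4+2] cycloaddition between the HOMO of the bis(silyloxy)diene and the LUMO of the C8=C9 bond, which is lowered by both the lactone and the formyl group; the C9–C11 bond should form ahead of the C8–C14 bond. The closest known reaction type is the Diels–Alder reaction of 2-formyl- and 2-alkoxycarbonyl-cycloalk-2-enones and α-acyl unsaturated lactones with 1-oxygenated and 1,4-dioxygenated butadienes. Ring C closes as a cyclohexene by suprafacial–suprafacial cycloaddition. The cis relation of C8 and C9 (cis-fused lactone) follows from the ring-locked cis geometry of the dienophile. The cis relation of C11 and C14 follows from the (E,E) geometry of 21. The relation between the two pairs is set by the endo position of the small planar formyl group (secondary orbital overlap, while the lactone ring with its spiro substituent sits exo), which places both silyloxy groups cis to the CHO. The absolute sense is set by the spiro centre C10: the diene should add to the face of C8=C9 flanked by C1 (H and the equatorial acetoxy group) and away from C5, whose CH2OTBDPS arm is buttressed by the C4 gem-dimethyl group. The step therefore needs endo over exo, one π-face, and C=C over the O=C15–C8=C9 heterodiene mode; these should be secured by the formyl group, the bulky silyl ether on the C5 side, and Lewis-acid-free thermal conditions with an s-cis-capable diene.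

Step 14
Reactants: 22 cycloadduct aldehyde; 23 ethynylmagnesium bromide
Product: 24 propargylic alcohol (C15 carbinol bearing the ethynyl group on C8; C15 epimers; otherwise as 22)
Conditions: 23, CeCl3, THF, −78 °C; then H2O
Reagents that add atoms: none
Why: 1,2-Addition of the ethynylcerium reagent (from 23 and CeCl3) to the neopentyl aldehyde should be faster than attack on the hindered lactone or the acetate; the C15 carbinol forms as a mixture of epimers, which does not matter because C15 becomes the ketone.

Step 15
Reactants: 24 propargylic alcohol
Product: 26 allylic alcohol 1-acetoxy-11,14-bis(tert-butyldimethylsilyloxy)-6-(tert-butyldiphenylsilyloxy)-15-hydroxy-6,7-secokaur-16-en-7,20-olide (C15 epimers), via vinylstannane 25 (not isolated)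
Conditions: Bu3SnH, AIBN, benzene, 80 °C (slow addition); then SiO2, CH2Cl2, 25 °C
Reagents that add atoms: none
Why: Radical chain enyne cyclization: the stannyl radical adds to the terminal alkyne carbon C17 and the vinyl radical at C16 closes 5-exo-trig onto C13 of the ring alkene. The tether at C8 allows attack only from the face of C15, which sets C13, and the C12 radical takes hydrogen from Bu3SnH; protodestannylation of the vinylstannane on silica gives the exocyclic methylene.

Step 16
Reactants: 26 allylic alcohol
Product: 27 silylated enone 1-acetoxy-11,14-bis(tert-butyldimethylsilyloxy)-6-(tert-butyldiphenylsilyloxy)-15-oxo-6,7-secokaur-16-en-7,20-olide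
Conditions: Dess–Martin periodinane, NaHCO3, CH2Cl2, 0 °C to 25 °C
Reagents that add atoms: none
Why: Dess–Martin oxidation of the secondary allylic alcohol gives the α-methylene ketone under buffered, non-basic conditions; C8 is quaternary and O14 is silylated, so neither epimerization nor retro-aldol cleavage is open.

Step 17
Reactants: 27 silylated enone
Product: 28 (1S,5R,8R,9S,10R,11S,13S,14R)-1-acetoxy-6,11,14-trihydroxy-15-oxo-6,7-secokaur-16-en-7,20-olide (CNP0225182.1)
Conditions: HF·pyridine, pyridine, THF, 0 °C to 25 °C
Reagents that add atoms: none
Why: Fluoride cleaves the three silyl ethers under acidic buffering, which should leave the acetate, the lactone and the enone untouched and avoids the basic medium in which the 14-hydroxy ketone would undergo retro-aldol cleavage.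

## Compound list

1 | 2,4,4-trimethylcyclohex-2-en-1-one | CC1=CC(C)(C)CCC1=O | starting material
2 | (S)-2,4,4-trimethylcyclohex-2-en-1-ol | CC1=CC(C)(C)CC[C@@H]1O | intermediate
3 | tributyl(iodomethyl)stannane | CCCC[Sn](CCCC)(CCCC)CI | starting material
4 | tributyl{[(S)-2,4,4-trimethylcyclohex-2-en-1-yl]oxymethyl}stannane | CC1=CC(C)(C)CC[C@@H]1OC[Sn](CCCC)(CCCC)CCCC | intermediate
5 | (R)-α-cyclogeraniol, (R)-(2,6,6-trimethylcyclohex-2-en-1-yl)methanol | CC1=CCCC(C)(C)[C@H]1CO | intermediate
6 | cis-epoxy alcohol, (1,3,3-trimethyl-7-oxabicyclo[4.1.0]heptan-2-yl)methanol, oxirane cis to CH2OH | C[C@]12O[C@H]1CCC(C)(C)[C@H]2CO | intermediate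
7 | cis-epoxy silyl ether, TBDPS ether of 6 | C[C@]12O[C@H]1CCC(C)(C)[C@H]2CO[Si](c3ccccc3)(c3ccccc3)C(C)(C)C | intermediate
8 | (1S,3R)-3-[(tert-butyldiphenylsilyloxy)methyl]-4,4-dimethyl-2-methylidenecyclohexan-1-ol | O[C@H]1CCC(C)(C)[C@@H](CO[Si](c2ccccc2)(c2ccccc2)C(C)(C)C)C1=C | intermediate
9 | spiro-epoxy alcohol, 8-[(tert-butyldiphenylsilyloxy)methyl]-7,7-dimethyl-1-oxaspiro[2.5]octan-4-ol, OH, CH2OSi and oxirane O cis | O[C@H]1CCC(C)(C)[C@@H](CO[Si](c3ccccc3)(c3ccccc3)C(C)(C)C)[C@]12CO2 | intermediate
10 | spiro-epoxy acetate, acetate of 9 | CC(=O)O[C@H]1CCC(C)(C)[C@@H](CO[Si](c3ccccc3)(c3ccccc3)C(C)(C)C)[C@]12CO2 | intermediate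
11 | 2,2,2-trifluoroethyl acrylate | C=CC(=O)OCC(F)(F)F | starting material
12 | hydroxy ester, 2,2,2-trifluoroethyl 3-[2-acetoxy-6-[(tert-butyldiphenylsilyloxy)methyl]-1-(hydroxymethyl)-5,5-dimethylcyclohexyl]propanoate | O=C(CC[C@]1(CO)[C@@H](OC(C)=O)CCC(C)(C)[C@H]1CO[Si](c2ccccc2)(c2ccccc2)C(C)(C)C)OCC(F)(F)F | intermediate (not isolated)
13 | spirolactone, 7-[(tert-butyldiphenylsilyloxy)methyl]-8,8-dimethyl-3-oxo-2-oxaspiro[5.5]undecan-11-yl acetate | O=C1CC[C@]2(CO1)[C@@H](OC(C)=O)CCC(C)(C)[C@H]2CO[Si](c3ccccc3)(c3ccccc3)C(C)(C)C | intermediate
14 | tert-butoxybis(dimethylamino)methane (Bredereck's reagent) | CN(C)C(OC(C)(C)C)N(C)C | starting material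
15 | enaminone, 4-[(dimethylamino)methylidene] derivative of 13 | CN(C)C=C1C[C@]2(COC1=O)[C@@H](OC(C)=O)CCC(C)(C)[C@H]2CO[Si](c3ccccc3)(c3ccccc3)C(C)(C)C | intermediate (not isolated)
16 | α-formyl spirolactone, 4-formyl derivative of 13 (C8 not defined, enol tautomer in equilibrium) | O=CC1C[C@]2(COC1=O)[C@@H](OC(C)=O)CCC(C)(C)[C@H]2CO[Si](c3ccccc3)(c3ccccc3)C(C)(C)C | intermediate
17 | selenide, 4-formyl-4-(phenylselanyl) derivative of 13 | O=CC1([Se]c3ccccc3)C[C@]2(COC1=O)[C@@H](OC(C)=O)CCC(C)(C)[C@H]2CO[Si](c4ccccc4)(c4ccccc4)C(C)(C)C | intermediate (not isolated)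
18 | dienophile, 7-[(tert-butyldiphenylsilyloxy)methyl]-4-formyl-8,8-dimethyl-3-oxo-2-oxaspiro[5.5]undec-4-en-11-yl acetate | O=CC1=C[C@]2(COC1=O)[C@@H](OC(C)=O)CCC(C)(C)[C@H]2CO[Si](c3ccccc3)(c3ccccc3)C(C)(C)C | intermediate
19 | (1E,3E)-buta-1,3-diene-1,4-diyl diacetate | CC(=O)O/C=C/C=C/OC(C)=O | starting material
20 | dilithium (1E,3E)-buta-1,3-diene-1,4-diolate | [Li+].[Li+].[O-]/C=C/C=C/[O-] | intermediate (not isolated)
21 | (1E,3E)-1,4-bis(tert-butyldimethylsilyloxy)buta-1,3-diene | CC(C)(C)[Si](C)(C)O/C=C/C=C/O[Si](C)(C)C(C)(C)C | intermediate
22 | cycloadduct aldehyde (C8-CHO, 11,14-bis-OTBS, C12=C13, cis-fused lactone) | O=C[C@@]23C(=O)OC[C@]4([C@@H](OC(C)=O)CCC(C)(C)[C@H]4CO[Si](c5ccccc5)(c5ccccc5)C(C)(C)C)[C@@H]2[C@@H](O[Si](C)(C)C(C)(C)C)C=C[C@H]3O[Si](C)(C)C(C)(C)C | intermediate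
23 | ethynylmagnesium bromide | C#C[Mg]Br | starting material
24 | propargylic alcohol (C15 epimers) | C#CC(O)[C@@]23C(=O)OC[C@]4([C@@H](OC(C)=O)CCC(C)(C)[C@H]4CO[Si](c5ccccc5)(c5ccccc5)C(C)(C)C)[C@@H]2[C@@H](O[Si](C)(C)C(C)(C)C)C=C[C@H]3O[Si](C)(C)C(C)(C)C | intermediate
25 | vinylstannane (C17-tributylstannyl derivative of 26, alkene geometry not defined) | CCCC[Sn](CCCC)(CCCC)C=C1C(O)[C@@]23C(=O)OC[C@]4([C@@H](OC(C)=O)CCC(C)(C)[C@H]4CO[Si](c5ccccc5)(c5ccccc5)C(C)(C)C)[C@@H]2[C@@H](O[Si](C)(C)C(C)(C)C)C[C@@H]1[C@H]3O[Si](C)(C)C(C)(C)C | intermediate (not isolated)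
26 | allylic alcohol, 15-hydroxy-16-ene with the bicyclo[3.2.1]octane closed (C15 epimers) | C=C1C(O)[C@@]23C(=O)OC[C@]4([C@@H](OC(C)=O)CCC(C)(C)[C@H]4CO[Si](c5ccccc5)(c5ccccc5)C(C)(C)C)[C@@H]2[C@@H](O[Si](C)(C)C(C)(C)C)C[C@@H]1[C@H]3O[Si](C)(C)C(C)(C)C | intermediate
27 | silylated enone, 6-O-TBDPS-11,14-di-O-TBS ether of 28 | C=C1C(=O)[C@@]23C(=O)OC[C@]4([C@@H](OC(C)=O)CCC(C)(C)[C@H]4CO[Si](c5ccccc5)(c5ccccc5)C(C)(C)C)[C@@H]2[C@@H](O[Si](C)(C)C(C)(C)C)C[C@@H]1[C@H]3O[Si](C)(C)C(C)(C)C | intermediate
28 | (1S,5R,8R,9S,10R,11S,13S,14R)-1-acetoxy-6,11,14-trihydroxy-15-oxo-6,7-secokaur-16-en-7,20-olide (CNP0225182.1) | C=C1C(=O)[C@@]23C(=O)OC[C@]4([C@@H](OC(C)=O)CCC(C)(C)[C@H]4CO)[C@@H]2[C@@H](O)C[C@@H]1[C@H]3O | target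

## Step count and least certain steps

Total step count: 17. Longest linear sequence: 16 (steps 1–11 and 13–17); step 12 is a one-step side branch.

Step 13 (key step). Three things may go wrong. Facial selectivity may be poor if the diene adds on the C5 side of the C8=C9 bond, because both flanking ring-A carbons carry equatorial substituents. The endo preference of the formyl group may be lost. An inverse-demand hetero-[4+2] addition of a silyl enol ether double bond to the O=C15–C8=C9 unit, or self-dimerization of 18 by the same mode, may outrun the slow attack at the hindered C9. The fallback sets out from 18 and 21 and returns at 22; it moves facial control from the substrate to a reagent and activation from heat to a Lewis acid. The formyl group of 18 is bound at −78 °C in CH2Cl2 by a chiral cationic oxazaborolidinium Lewis acid (a diphenylprolinol-derived B-aryl oxazaborolidine protonated by triflimide). The catalyst enantiomer is chosen to block the C5 face, the aldehyde-bound complex should react in the all-carbon mode, and the low temperature suppresses dimerization. No new compound arises.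

Step 3. The C5 terminus is flanked by the C4 gem-dimethyl group, so a [1,2]-shift or simple protonation of the carbanion may compete with the [2,3]-shift, and chirality transfer would then be lost with the material. The fallback sets out from 1 and returns at 5. Reduction of 1 with the (S)-oxazaborolidine gives (R)-2,4,4-trimethylcyclohex-2-en-1-ol F1. Esterification with picolinic acid (DCC, DMAP) gives (R)-2,4,4-trimethylcyclohex-2-en-1-yl picolinate F2. Copper-catalysed anti-SN2' substitution with (isopropoxydimethylsilyl)methylmagnesium chloride (CuBr·SMe2) places the silylmethyl group on C5 on the face opposite to the leaving group and gives (R)-isopropoxydimethyl[(2,6,6-trimethylcyclohex-2-en-1-yl)methyl]silane F3. Tamao oxidation (H2O2, KF, KHCO3) then gives 5.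

Step 9. The tertiary C10 radical may be reduced by a second equivalent of trivalent titanium before it adds to 11. Elimination of the β-acetoxy or β-titanoxy group would then give alkenes, and the acetyl group may also migrate from O1 to the C20 titanium alkoxide before lactonization. The fallback sets out from 9 and returns at 13. Silylation of 9 (TESCl, imidazole) gives the spiro-epoxy triethylsilyl ether F4. The same titanocene-mediated coupling with 11 gives the spirolactone triethylsilyl ether F5; a silyloxy group is a poorer leaving group than acetoxy and cannot migrate as an acyl group. PPTS in methanol removes the triethylsilyl group beside the TBDPS ether to give the hydroxy spirolactone F6, and acetylation (Ac2O, pyridine) gives 13.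

Step 10. The liberated dimethylamine may cleave the C1 acetate by aminolysis at 90 °C, or the reagent may attack the acetate methyl group, so that chemoselectivity for the lactone α-methylene is lost. The fallback sets out from 10 and returns at 16; the formyl carbon is brought in with the radical acceptor. Coupling of 10 under the conditions of step 9 with 2,2,2-trifluoroethyl 2-(dimethoxymethyl)acrylate F7 gives the α-(dimethoxymethyl) spirolactone F8, and mild acetal hydrolysis (aqueous trifluoroacetic acid, CH2Cl2, 0 °C) gives 16. Neither an enolate nor an amine is involved.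

Step 15. The vinyl radical may be reduced before it cyclizes, may abstract the activated H14 by 1,5-hydrogen transfer, or may close 6-endo onto C12; protodestannylation may also be incomplete or may ionize the allylic alcohol. The fallback sets out from 24 and returns at 26; it closes ring D by an organopalladium path. Hydridopalladium generated from Pd2(dba)3, tri(o-tolyl)phosphine and acetic acid adds across the alkyne, and the vinylpalladium carbopalladates C12=C13 in the 5-exo mode. The C12–Pd bond has no syn β-hydrogen (H11 and H13 lie on the opposite face) and is reduced by Et3SiH, so the exocyclic methylene forms directly. No new compound arises.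

## Further compounds

F0 | step 13 | none | none
F1 | step 3 | (R)-2,4,4-trimethylcyclohex-2-en-1-ol | CC1=CC(C)(C)CC[C@H]1O
F2 | step 3 | (R)-2,4,4-trimethylcyclohex-2-en-1-yl picolinate | CC1=CC(C)(C)CC[C@H]1OC(=O)c2ccccn2
F3 | step 3 | (R)-isopropoxydimethyl[(2,6,6-trimethylcyclohex-2-en-1-yl)methyl]silane | CC1=CCCC(C)(C)[C@H]1C[Si](C)(C)OC(C)C
F4 | step 9 | spiro-epoxy triethylsilyl ether, TES ether of 9 | CC[Si](CC)(CC)O[C@H]1CCC(C)(C)[C@@H](CO[Si](c3ccccc3)(c3ccccc3)C(C)(C)C)[C@]12CO2
F5 | step 9 | spirolactone triethylsilyl ether, 11-O-TES analogue of 13 | O=C1CC[C@]2(CO1)[C@@H](O[Si](CC)(CC)CC)CCC(C)(C)[C@H]2CO[Si](c3ccccc3)(c3ccccc3)C(C)(C)C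
F6 | step 9 | hydroxy spirolactone, 11-hydroxy analogue of 13 | O=C1CC[C@]2(CO1)[C@@H](O)CCC(C)(C)[C@H]2CO[Si](c3ccccc3)(c3ccccc3)C(C)(C)C
F7 | step 10 | 2,2,2-trifluoroethyl 2-(dimethoxymethyl)acrylate | C=C(C(OC)OC)C(=O)OCC(F)(F)F
F8 | step 10 | α-(dimethoxymethyl) spirolactone, dimethyl acetal of 16 | COC(OC)C1C[C@]2(COC1=O)[C@@H](OC(C)=O)CCC(C)(C)[C@H]2CO[Si](c3ccccc3)(c3ccccc3)C(C)(C)C
F0 | step 15 | none | none
A1 | alternative 1 | aldehyde for ketyl–olefin closure of ring C (C8=C9 spirolactone with the C14(OTBS)–C13(isopropenyl)–C12–C11HO chain on C8) | O=CC[C@@H](C(C)=C)[C@@H](O[Si](C)(C)C(C)(C)C)C1=C[C@]2(COC1=O)[C@@H](OC(C)=O)CCC(C)(C)[C@H]2CO[Si](c3ccccc3)(c3ccccc3)C(C)(C)C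
A2 | alternative 2 | methyl (3S)-3-(tert-butyldimethylsilyloxy)-6-oxocyclohex-1-ene-1-carboxylate | COC(=O)C1=C[C@@H](O[Si](C)(C)C(C)(C)C)CCC1=O
A3 | alternative 2 | β-keto spirolactone from radical coupling (C14 ketone, C8–H not defined) | O=C1C2C(=O)OC[C@]4([C@@H](OC(C)=O)CCC(C)(C)[C@H]4CO[Si](c5ccccc5)(c5ccccc5)C(C)(C)C)[C@@H]2[C@@H](O[Si](C)(C)C(C)(C)C)CC1
A4 | alternative 3 | 1-acetoxy-6,7,11,14-tetrahydroxy-7,20-epoxykaur-16-en-15-one (6,7-diol hemiketal) | C=C1C(=O)[C@@]23[C@]5(O)OC[C@]4([C@@H](OC(C)=O)CCC(C)(C)[C@H]4[C@@H]5O)[C@@H]2[C@@H](O)C[C@@H]1[C@H]3O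
A5 | alternative 3 | 1-acetoxy-11,14-dihydroxy-6,15-dioxo-6,7-secokaur-16-en-7,20-olide (seco aldehyde) | C=C1C(=O)[C@@]23C(=O)OC[C@]4([C@@H](OC(C)=O)CCC(C)(C)[C@H]4C=O)[C@@H]2[C@@H](O)C[C@@H]1[C@H]3O
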